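## The problem

Atoms are numbered along the SMILES string: C2 is the isopropyl methine, then C4, C5, C6, C7, C8, C9, C10 (methyl on C9), C11, C12, C13, C14, C15 (O16), C17 (Br), C19, C20, C21 (C22 methyl, O23). Ring A is C8/C9/C17/C19/C20/C21, ring B is C7/C8/C9/C11/C12/C13, ring D is C6/C7/C13/C14/C15, and ring C is the bridge ring C4/C5/C6/C7/C13.

- **Ring system.** Rings A and B form a trans-fused decalin with an angular methyl on C9. Ring B shares its C13–C7 edge with a bicyclo[2.2.1]heptane whose bridgeheads are C13 (quaternary) and C6, with C7 as the one-carbon bridge.
- **Stereocenters.** There are nine: 4S, 6R, 7S, 8S, 9S, 13S, 15R, 17S, 21R. Two are quaternary carbons (C9, C13) and one is a tertiary carbinol (C21).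
- **Chain of control.** C15 can be bought. It places C6 (trans addition), C6 directs the face at C7, the dienophile geometry and the endo rule tie C9 to C7, and C8 is epimerisable next to the C21 carbonyl. The tether fixes C13, and the exo preference of the bicycle sets C4. The axial C10 methyl then steers reagents at C21 and C17.
- **Fragile groups.** The equatorial secondary bromide at C17 sits beside quaternary C9 and is prone to elimination and 1,2-methyl shift. The axial tertiary alcohol at C21 ionises in acid. The bromide must therefore come last but one, and the tertiary alcohol after all acid chemistry.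
- **Crowding.** The exo oxygen on C15 lies against H8, so once the bicycle exists only the trans ring fusion is comfortable.
- **Feature that enables the key step.** C9 (angular methyl) and C8 are flanked by C17 and C21, both functionalised and 1,4-related. This is the pattern of a methylbenzoquinone double bond. The C13–C7 edge of ring B is also an edge of five-membered ring D, which is the pattern of a 1-vinylcyclopentene. A quinone Diels–Alder reaction forming C9–C11 and C8–C7 therefore closes ring B.

## Retrosynthesis

**O–Si and C17–Br.** Target 19 is traced to silyl ether 18 and then to axial alcohol 17. The bromide cannot survive tin hydride, SmI2 or Grignard steps, so it is made last from the C17 alcohol by inversion. The forward step must achieve SN2 at a neopentyl-type centre ahead of elimination.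

**C21–C22, C17–H and C20–O.** Diol 17 comes from hydroxy ketone 16 by methyl addition, and 16 from methoxy diketone 14. The two ring A ketones of a plain 1,4-dione differ only in hindrance. Keeping the quinone methoxy group on C20 until this point lets SmI2 turn C21 into an enolate while the hydride reduces C17. This is preferred to relying on steric discrimination by a methyl nucleophile.

**C2–H and C13–C4.** Ketone 14 comes from tertiary chloride 13, and 13 from enedione chloride 12 by enedione reduction (tin hydride would attack the enedione, so zinc comes first). Cutting C13–C4 in 12 gives trans enedione 11, a 1,6-diene made of the ring B alkene and a prenyl group. This cut is preferred to C4–C5 or C5–C6 because all five bridge carbons then arrive as one prenyl unit that is inert in the cycloaddition. The forward reaction is a proton-initiated 5-exo cation–olefin closure with chloride capture. Reversible protonation is used because no reagent can pick the ring alkene over the prenyl alkene irreversibly.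

**C8 epimer.** Trans enedione 11 comes from the cis adduct 10 by enolisation toward C21.

**C9–C11 and C8–C7 (key cut).** Adduct 10 is split into diene 7 and quinone 9. This removes ring B, two C–C bonds and three stereocenters at once and leaves two small fragments. The forward reaction must be site-, regio-, endo- and face-selective.

**C12–C13 and C5–C6.** Diene 7 comes from enol triflate 5 and vinylstannane 6. Triflate 5 comes from silyl enol ether 3, made from commercial enone 1 and prenyl reagent 2 by trans conjugate addition.

**Quinone.** Quinone 9 comes from phenol 8 by para oxidation.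

## Roads not taken

**Alternative 1:** The C4–C5 bond is cut. KOt-Bu would enolise an acetonyl side chain on C13 at C4, and the enolate would displace a primary tosylate on C5 to give the exo-acetyl norbornane A1.
- Merits: a 5-exo SN2 closure on a primary sulfonate is more dependable than the cationic closure chosen here. The acetyl group can be equilibrated to the exo position, so C4 is under thermodynamic control.
- Weak points: the whole A/B/D tricycle with a quaternary C13 bearing the acetonyl chain must be built linearly first. Three oxygen functions need three different protecting groups. The acetyl group still has to be turned into isopropyl (methylenation, hydrogenation).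
- Comparison: the chosen plan cannot match the reliability of this bridge closure. It offers convergence instead: ring B and three stereocenters form in one step, and the prenyl group already carries the isopropyl carbons at the right oxidation level.

**Alternative 2:** The C13–C7, C14–C15 and C15–C6 bonds are cut. Co2(CO)8 would join a butynyl group on C9, a vinyl group on C8 and CO to give the tricyclic cyclopentenone A2.
- Merits: an intramolecular Pauson–Khand reaction is as dependable as the Diels–Alder reaction for ring formation. It installs the C15 oxygen directly, and the enone offers a handle at C13.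
- Weak points: ring A with vicinal C9 (quaternary) and C8 trans substituents must be made first. A2 has no substituent on C6 and no bridge, so a conjugate addition to a hindered β,β-disubstituted enone, a C6 alkylation and a ring closure are still needed. The C15 ketone must later be reduced to the exo alcohol.
- Comparison: ring construction is equally good. The chosen plan has the shorter path after annulation, because its diene already carries the C6 side chain and the C15 stereocenter.

**Alternative 3:** The C11–C12 and C13–C4 bonds are cut. Bu3SnH would turn a neopentyl iodide into the C11 radical, which closes ring B 6-endo at C12; the tertiary C13 radical then closes the bridge 5-exo at C4, and the C2 radical takes hydrogen to give A3.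
- Merits: two rings form in one operation. Radical termination gives the isopropyl group directly with no cation to rearrange, which is mechanistically cleaner than step 7 of the chosen route.
- Weak points: the first closure must go 6-endo in competition with 5-exo attack at C13 and with simple reduction. The precursor needs rings A and D joined through C8–C7, with C7, C8 and C9 set without the help of ring B.
- Comparison: the chosen plan sets C7–C9 by a cycloaddition of known selectivity. It keeps a radical closure of the same C13–C4 bond in reserve as the fallback for step 7.

Key step: step 5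

Remark on the chemistry: prenylmagnesium chloride (2) is taken as the commercial THF solution. Compounds 13 and 14 are drawn as the equatorial C20 methoxy epimers; the C20 configuration is destroyed in step 10, so either epimer serves.

## Steps

Step 1
Reactants: 1 (R)-4-(tert-butyldimethylsilyloxy)cyclopent-2-en-1-one; 2 prenylmagnesium chloride
Product: 3 (3R,4R)-4-(tert-butyldimethylsilyloxy)-3-(3-methylbut-2-en-1-yl)-1-(trimethylsilyloxy)cyclopent-1-ene
Conditions: 2 (1.3 equiv), CuBr·SMe2 (1.4 equiv), LiCl, THF, −78 °C; then TMSCl (2 equiv) and 1, −78 °C; Et3N, pentane work-up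
Reagents that add atoms: chlorotrimethylsilane, C[Si](C)(C)Cl
Why: Conjugate addition of a preformed allylic copper reagent with silyl trapping; such reagents transfer the prenyl group through its CH2 terminus, and attack anti to the silyloxy group sets C6 trans to C15 as in 1,4-additions to 4-silyloxycyclopentenones. TMSCl fixes the C13=C7 enolate before it can equilibrate toward C14 and expel the silyloxy group.

Step 2
Reactants: 3
Product: 5 (3R,4R)-4-(tert-butyldimethylsilyloxy)-3-(3-methylbut-2-en-1-yl)cyclopent-1-en-1-yl trifluoromethanesulfonate, via lithium enolate 4 (not isolated)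
Conditions: MeLi (1.05 equiv), THF, 0 °C; then N-(5-chloro-2-pyridyl)triflimide (1.2 equiv), −78 → −20 °C
Reagents that add atoms: N-(5-chloro-2-pyridyl)bis(trifluoromethanesulfonyl)imide, O=S(=O)(N(c1ccc(Cl)cn1)S(=O)(=O)C(F)(F)F)C(F)(F)F
Why: MeLi cleaves the O–SiMe3 bond to the regiodefined lithium enolate, which is O-sulfonylated at low temperature faster than it can equilibrate; no stereocenter is touched.

Step 3
Reactants: 5; 6 tributyl(vinyl)stannane
Product: 7 tert-butyldimethyl{[(1R,2R)-2-(3-methylbut-2-en-1-yl)-4-vinylcyclopent-3-en-1-yl]oxy}silane
Conditions: Pd(PPh3)4 (5 mol %), LiCl (3 equiv), THF, 60 °C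
Reagents that add atoms: none
Why: Stille coupling of an enol triflate with a vinylstannane under zerovalent palladium catalysis forms C13–C12 and the diene; the allylic stereocenters are not involved.

Step 4
Reactants: 8 2-methoxy-5-methylphenol
Product: 9 2-methoxy-5-methyl-1,4-benzoquinone
Conditions: (KSO3)2NO (2.2 equiv), KH2PO4 buffer, H2O/acetone, 0 → 23 °C
Reagents that add atoms: potassium nitrosodisulfonate, [K+].[K+].[O]N(S(=O)(=O)[O-])S(=O)(=O)[O-]
Why: Teuber oxidation; the nitrosodisulfonate radical converts phenols with a free para position into para-quinones, and the position para to the hydroxyl of 8 is unsubstituted.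

Step 5
Reactants: 7; 9
Product: 10 cis-fused tricyclic enedione adduct (rings A, B, D; C12=C13; 15-silyloxy, 6-prenyl, 20-methoxy, 17,21-dione; H7, H8 and the C10 methyl on one face of ring B)
Conditions: 9 (1.5 equiv), toluene (1 M), BHT (cat.), 90 °C, sealed tube, dark
Reagents that add atoms: none
Why: Concerted, asynchronous thermal [4+2] cycloaddition between the s-cis diene C11=C12–C13=C7 of 7 and the methyl-bearing C9=C8 bond of 9; the closest known type is the thermal Diels–Alder reaction of this quinone with butadiene or 1-vinylcycloalkenes, which gives cis-fused angular-methyl decalindiones. Ring B closes as a cyclohexene by formation of C9–C11 and C8–C7 in one step, leaving C12=C13 exocyclic to ring D. Site selectivity comes from the methoxy group, which makes C19=C20 part of a vinylogous ester and leaves only C9=C8 reactive. The C21 carbonyl, which is not conjugated to the methoxy oxygen, is the stronger acceptor and makes C9 the electrophilic terminus that bonds to the unsubstituted, more nucleophilic diene terminus C11; a monodentate Lewis acid would bind the C17 carbonyl and reverse this, hence purely thermal conditions. C9 and C8 keep the cis relationship of the dienophile (suprafacial addition). C7 is set by approach of the quinone to the ring D face opposite the neighbouring prenyl group on C6, the same relationship (trans to the adjacent group, cis to the remote silyloxy group) that governs electrophile capture by prostaglandin-type cyclopentane enolates. The endo transition state, with the quinone carbonyls under C12–C13, places H7 cis to H8 and to the C10 methyl, so C7 and C9 are as in the target and only C8 needs correction. The adduct cannot aromatise because C9 is quaternary.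

Step 6
Reactants: 10
Product: 11 trans-fused tricyclic enedione (C8 epimer of 10; H8 trans to the C10 methyl and to H7)
Conditions: NaOMe (0.2 equiv), MeOH, 0 → 23 °C; AcOH quench
Reagents that add atoms: none
Why: Base-mediated epimerisation through the C21 enolate; C8 is the only enolisable stereocenter, and the trans-fused angular-methyl decalindione is the thermodynamic isomer, as in the classical cis-to-trans isomerisation of such quinone adducts. Methoxide exchange at C20 is degenerate.

Step 7
Reactants: 11
Product: 12 tetracyclic tertiary chloride (C13–C4 closed; 2-chloropropan-2-yl group exo on C4; methoxy enedione intact)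
Conditions: SnCl4 (3 equiv), anhydrous HCl (2 equiv, CH2Cl2 solution), CH2Cl2, −78 °C; then Et3N, MeOH, −78 °C
Reagents that add atoms: hydrogen chloride, Cl
Why: Proton-initiated cation–olefin cyclisation with chloride termination: Markovnikov protonation of C12=C13 gives the tertiary C13 cation, 5-exo attack by C4 of the prenyl alkene closes the bicyclo[2.2.1]heptane, and the tertiary C2 cation collapses with chloride, while protonation of the prenyl alkene is reversible and unproductive. C13 is fixed by the tether (the bridge can only form on the ring D face that carries C5), and C4 is set with the C2 group exo, toward the C7 bridge hydrogen and away from the C14–C15 bridge. Low temperature and a chloride-rich counter-ion (SnCl5−) are chosen so that capture outruns hydride and alkyl shifts.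

Step 8
Reactants: 12
Product: 13 tetracyclic 20-methoxy-17,21-dione tertiary chloride (C19=C20 reduced)
Conditions: Zn dust (10 equiv), AcOH, 23 °C
Reagents that add atoms: none
Why: Zinc/acetic acid reduction of a conjugated enedione to the saturated 1,4-diketone, standard for quinone Diels–Alder adducts; the tertiary chloride and silyl ether are inert, and C8 stays trans because that is its stable configuration.

Step 9
Reactants: 13
Product: 14 tetracyclic 4-isopropyl-20-methoxy-17,21-dione
Conditions: Bu3SnH (3 equiv), AIBN (0.2 equiv), toluene, 100 °C
Reagents that add atoms: none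
Why: Radical-chain dehalogenation of a tertiary chloride; the C2 radical takes hydrogen from Bu3SnH, C2 is not stereogenic and C4 is untouched. The step follows step 8 because tin hydride would reduce the enedione.

Step 10
Reactants: 14
Product: 16 tetracyclic 17-hydroxy-21-ketone (C17 hydroxyl axial, anti to the C10 methyl), via samarium enolate 15 (not isolated)
Conditions: SmI2 (2.3 equiv), THF, −78 °C; then LiBH(s-Bu)3 (1.5 equiv), −78 → −40 °C; NH4Cl (aq)
Reagents that add atoms: none
Why: SmI2 cleaves the C20–OMe bond of the α-methoxy ketone (known reductive cleavage of α-alkoxy ketones) and leaves C21 masked as its trivalent samarium enolate, so the borohydride can only reduce the C17 ketone. Equatorial hydride delivery, normal for this bulky reagent on cyclohexanones beside a quaternary carbon, gives the axial C17 alcohol; work-up returns the C21 ketone.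

Step 11
Reactants: 16
Product: 17 tetracyclic 17,21-diol (C21 methyl equatorial, C21 hydroxyl axial and syn to the C10 methyl)
Conditions: MeMgBr (4 equiv), CeCl3 (4 equiv), THF, −78 → 0 °C
Reagents that add atoms: methylmagnesium bromide, C[Mg]Br
Why: Grignard addition to the only ketone, with CeCl3 to suppress enolisation; the axial face of C21 is blocked by the syn-axial C10 methyl, so the methyl group enters equatorially and the new hydroxyl is axial as in the target.

Step 12
Reactants: 17
Product: 18 C15 silyl ether of the target (C17 bromide equatorial)
Conditions: CBr4 (3 equiv), PPh3 (3 equiv), 2,6-lutidine (1 equiv), CH2Cl2, 0 → 23 °C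
Reagents that add atoms: carbon tetrabromide, BrC(Br)(Br)Br
Why: Appel reaction; the alkoxyphosphonium of the axial secondary alcohol is displaced by bromide with inversion to the equatorial bromide, the established way (bulky hydride, then PPh3/CBr4) to equatorial bromides beside quaternary carbons in brominated terpenoids. The axial tertiary C21 hydroxyl is too hindered to be activated at this temperature.

Step 13
Reactants: 18
Product: 19 (4S,6R,7S,8S,9S,13S,15R,17S,21R)-17-bromo-4-isopropyl-9,21-dimethyl tetracyclic 15,21-diol (target)
Conditions: HF·pyridine, pyridine, THF, 0 → 23 °C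
Reagents that add atoms: none
Why: Buffered fluoride cleavage of the Si–O bond; the equatorial bromide has no anti-periplanar hydrogen for elimination, and the tertiary alcohol does not ionise under these conditions.

## Compound list

1 | (R)-4-(tert-butyldimethylsilyloxy)cyclopent-2-en-1-one | O=C1C=C[C@H](O[Si](C)(C)C(C)(C)C)C1 | starting material
2 | prenylmagnesium chloride (3-methylbut-2-en-1-ylmagnesium chloride) | CC(C)=CC[Mg]Cl | starting material
3 | (3R,4R)-4-(tert-butyldimethylsilyloxy)-3-(3-methylbut-2-en-1-yl)-1-(trimethylsilyloxy)cyclopent-1-ene | C[Si](C)(C)OC1=C[C@@H](CC=C(C)C)[C@H](O[Si](C)(C)C(C)(C)C)C1 | intermediate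
4 | lithium (3R,4R)-4-(tert-butyldimethylsilyloxy)-3-(3-methylbut-2-en-1-yl)cyclopent-1-en-1-olate (not isolated) | [Li]OC1=C[C@@H](CC=C(C)C)[C@H](O[Si](C)(C)C(C)(C)C)C1 | intermediate
5 | (3R,4R)-4-(tert-butyldimethylsilyloxy)-3-(3-methylbut-2-en-1-yl)cyclopent-1-en-1-yl trifluoromethanesulfonate | O=S(=O)(OC1=C[C@@H](CC=C(C)C)[C@H](O[Si](C)(C)C(C)(C)C)C1)C(F)(F)F | intermediate
6 | tributyl(vinyl)stannane | CCCC[Sn](CCCC)(CCCC)C=C | starting material
7 | tert-butyldimethyl{[(1R,2R)-2-(3-methylbut-2-en-1-yl)-4-vinylcyclopent-3-en-1-yl]oxy}silane (prenyl silyloxy vinylcyclopentene) | C=CC1=C[C@@H](CC=C(C)C)[C@H](O[Si](C)(C)C(C)(C)C)C1 | intermediate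
8 | 2-methoxy-5-methylphenol | COc1ccc(C)cc1O | starting material
9 | 2-methoxy-5-methyl-1,4-benzoquinone | COC1=CC(=O)C(C)=CC1=O | intermediate
10 | cis-fused tricyclic enedione adduct (H7, H8 and C10 methyl cis; C15 silyloxy on the ring D face of C8; prenyl on the opposite face) | CC(C)=CC[C@H]1[C@H](O[Si](C)(C)C(C)(C)C)CC2=CC[C@]3(C)C(=O)C=C(OC)C(=O)[C@@H]3[C@H]12 | intermediate
11 | trans-fused tricyclic enedione (C8 epimer of 10) | CC(C)=CC[C@H]1[C@H](O[Si](C)(C)C(C)(C)C)CC2=CC[C@]3(C)C(=O)C=C(OC)C(=O)[C@H]3[C@H]12 | intermediate
12 | tetracyclic methoxy enedione with exo 2-chloropropan-2-yl group on C4 | CC(C)(Cl)[C@@H]1C[C@@H]2[C@H]3[C@H]4[C@](C)(CC[C@@]31C[C@H]2O[Si](C)(C)C(C)(C)C)C(=O)C=C(OC)C4=O | intermediate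
13 | tetracyclic 20-methoxy-17,21-dione with exo 2-chloropropan-2-yl group on C4 (C20 methoxy drawn equatorial) | CC(C)(Cl)[C@@H]1C[C@@H]2[C@H]3[C@H]4[C@](C)(CC[C@@]31C[C@H]2O[Si](C)(C)C(C)(C)C)C(=O)C[C@@H](OC)C4=O | intermediate
14 | tetracyclic 4-exo-isopropyl-20-methoxy-17,21-dione | CC(C)[C@@H]1C[C@@H]2[C@H]3[C@H]4[C@](C)(CC[C@@]31C[C@H]2O[Si](C)(C)C(C)(C)C)C(=O)C[C@@H](OC)C4=O | intermediate
15 | C21 diiodosamarium enolate of the 17-ketone (C20=C21; not isolated) | CC(C)[C@@H]1C[C@@H]2[C@H]3[C@H]4[C@](C)(CC[C@@]31C[C@H]2O[Si](C)(C)C(C)(C)C)C(=O)CC=C4O[Sm](I)I | intermediate
16 | tetracyclic 17-axial-hydroxy-21-ketone | CC(C)[C@@H]1C[C@@H]2[C@H]3[C@H]4[C@](C)(CC[C@@]31C[C@H]2O[Si](C)(C)C(C)(C)C)[C@H](O)CCC4=O | intermediate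
17 | tetracyclic 17,21-diol (C17 hydroxyl axial; C21 hydroxyl axial, methyl equatorial) | CC(C)[C@@H]1C[C@@H]2[C@H]3[C@H]4[C@](C)(CC[C@@]31C[C@H]2O[Si](C)(C)C(C)(C)C)[C@H](O)CC[C@@]4(C)O | intermediate
18 | C15 tert-butyldimethylsilyl ether of the target (C17 bromide equatorial) | CC(C)[C@@H]1C[C@@H]2[C@H]3[C@H]4[C@](C)(CC[C@@]31C[C@H]2O[Si](C)(C)C(C)(C)C)[C@@H](Br)CC[C@@]4(C)O | intermediate
19 | (4S,6R,7S,8S,9S,13S,15R,17S,21R)-17-bromo-4-isopropyl-9,21-dimethyl tetracyclic 15,21-diol (CNP0317598.2; locants as defined under "The problem") | CC(C)[C@@H]1C[C@@H]2[C@H]3[C@H]4[C@](C)(CC[C@@]31C[C@H]2O)[C@@H](Br)CC[C@@]4(C)O | target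

## Step count and least certain steps

Total step count: 13. Longest linear sequence: 12 steps (1 to 19 through steps 1–3 and 5–13). The quinone branch is one step (step 4).

**Step 5 (key step).**
- What may go wrong: loss of facial selectivity, because the C15 silyloxy group lies on the face the quinone must use and partly offsets the shielding by the prenyl group. The trisubstituted dienophile bond may also react slowly, giving the diene time to dimerise.
- Fallback: starting from 7, the silyl group is removed (Bu4NF, THF) to give the dienol (1R,2R)-2-(3-methylbut-2-en-1-yl)-4-vinylcyclopent-3-en-1-ol F1. The cycloaddition with 9 is then run in benzene, where a hydrogen bond from the C15 hydroxyl to the C21 carbonyl steers the quinone to the hydroxyl face. That is the required face, and the product is the hydroxy adduct F2. Silylation (TBSCl, imidazole, DMF) returns to 10.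

**Step 7.**
- What may go wrong: the cyclisation is outrun by simple hydrochlorination of either alkene. After ring closure, a 1,2-hydride shift from C4 to the C2 cation, followed by Wagner–Meerwein shifts, can scramble C4 and the skeleton. The ring B alkene can migrate toward conjugation with the C21 carbonyl. The silyl ether may be lost in the acid.
- Fallback: the closure is done by radicals instead of cations. Starting from 11, Zn/AcOH gives the uncyclised methoxy diketone F3. Hydrogen-atom transfer from a metal hydride (Mn(dpm)3, PhSiH3, t-BuOOH, i-PrOH) to C12 then generates the tertiary C13 radical, which closes 5-exo onto C4; the C2 radical takes hydrogen and gives 14 directly. The radical cannot undergo hydride or alkyl shifts. The price is that hydrogen-atom transfer to the prenyl alkene is not suppressed and costs material.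

**Step 12.**
- What may go wrong: elimination toward C19 (the axial leaving group has an anti-periplanar hydrogen) and 1,2-shift of the C10 methyl compete with a slow SN2 displacement at a carbon flanked by quaternary C9. The tertiary alcohol may dehydrate.
- Fallback: activation and displacement are separated. Starting from 17, chloromethanesulfonyl chloride and pyridine give the C17 chloromethanesulfonate F4, a leaving group that favours SN2 over ionisation. LiBr in DMF then displaces it with inversion to give 18.

**Step 1.**
- What may go wrong: transfer of the prenyl group through its substituted terminus (giving a 1,1-dimethylallyl group) or 1,2-addition of the allylic organometallic.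
- Fallback: the regiochemical question is removed by adding an allyl group and building the prenyl terminus afterwards. Starting from 1, allylmagnesium bromide/CuBr·SMe2/TMSCl gives the allyl silyl enol ether F5. MeLi and then the pyridyl triflimide give the allyl enol triflate F6. Cross metathesis with 2-methyl-2-butene (second-generation Grubbs catalyst, (H2IMes)(PCy3)Cl2Ru=CHPh) returns to 5.

**Step 10.**
- What may go wrong: proton leakage or equilibration of the samarium enolate, which lets the hydride reach C21, and slow reduction of the hindered C17 ketone at low temperature.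
- Fallback: the ketones are told apart by hindrance instead. Starting from 14, SmI2 in THF/MeOH gives the 17,21-diketone F7. MeTi(OiPr)3, which adds only to the less hindered ketone and from the equatorial side, gives the 21-hydroxy-17-ketone F8. LiBH(s-Bu)3 then gives 17.

Further compounds
F1 | step 5 | (1R,2R)-2-(3-methylbut-2-en-1-yl)-4-vinylcyclopent-3-en-1-ol | C=CC1=C[C@@H](CC=C(C)C)[C@H](O)C1
F2 | step 5 | C15-hydroxy cis-fused enedione adduct (10 without the silyl group) | CC(C)=CC[C@H]1[C@H](O)CC2=CC[C@]3(C)C(=O)C=C(OC)C(=O)[C@@H]3[C@H]12
F3 | step 7 | trans-fused tricyclic 20-methoxy-17,21-dione with C12=C13 and prenyl group intact | CC(C)=CC[C@H]1[C@H](O[Si](C)(C)C(C)(C)C)CC2=CC[C@]3(C)C(=O)C[C@@H](OC)C(=O)[C@H]3[C@H]12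
F4 | step 12 | C17 chloromethanesulfonate of diol 17 | CC(C)[C@@H]1C[C@@H]2[C@H]3[C@H]4[C@](C)(CC[C@@]31C[C@H]2O[Si](C)(C)C(C)(C)C)[C@H](OS(=O)(=O)CCl)CC[C@@]4(C)O
F5 | step 1 | (3R,4R)-3-allyl-4-(tert-butyldimethylsilyloxy)-1-(trimethylsilyloxy)cyclopent-1-ene | C[Si](C)(C)OC1=C[C@@H](CC=C)[C@H](O[Si](C)(C)C(C)(C)C)C1
F6 | step 1 | (3R,4R)-3-allyl-4-(tert-butyldimethylsilyloxy)cyclopent-1-en-1-yl trifluoromethanesulfonate | O=S(=O)(OC1=C[C@@H](CC=C)[C@H](O[Si](C)(C)C(C)(C)C)C1)C(F)(F)F
F7 | step 10 | tetracyclic 4-exo-isopropyl-17,21-dione | CC(C)[C@@H]1C[C@@H]2[C@H]3[C@H]4[C@](C)(CC[C@@]31C[C@H]2O[Si](C)(C)C(C)(C)C)C(=O)CCC4=O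
F8 | step 10 | tetracyclic 21-hydroxy-21-methyl-17-ketone | CC(C)[C@@H]1C[C@@H]2[C@H]3[C@H]4[C@](C)(CC[C@@]31C[C@H]2O[Si](C)(C)C(C)(C)C)C(=O)CC[C@@]4(C)O
A1 | alternative 1 | tetracyclic exo-acetyl norbornane (C15 triisopropylsilyl ether, C17 tert-butyldimethylsilyl ether, C21 dioxolane) | CC(=O)[C@@H]1C[C@@H]2[C@H]3[C@H]4[C@](C)(CC[C@@]31C[C@H]2O[Si](C(C)C)(C(C)C)C(C)C)[C@H](O[Si](C)(C)C(C)(C)C)CCC45OCCO5
A2 | alternative 2 | tricyclic cyclopentenone (C17 tert-butyldimethylsilyl ether, C21 dioxolane) | C1[C@H]2[C@H]3[C@](C)(CCC2=CC1=O)[C@H](O[Si](C)(C)C(C)(C)C)CCC34OCCO4
A3 | alternative 3 | tetracyclic C17 alcohol with C21 dioxolane and C15 tert-butyldimethylsilyl ether | CC(C)[C@@H]1C[C@@H]2[C@H]3[C@H]4[C@](C)(CC[C@@]31C[C@H]2O[Si](C)(C)C(C)(C)C)[C@H](O)CCC45OCCO5
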